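**Retrosynthetic overview**

- The strategy rests on the γ-hydroxy acid pattern of the cyclohexane (ring C5–C10). The C8 carbinol oxygen and the C12 carboxyl are 1,4-related through C7 and C11, so C7–C8 is cut to an acyclic C8 aldehyde carrying an (E)-enoate (C7=C11–C12). A cathodic reductive coupling re-forms this bond.
- After ring closure: C8–O silylation, methylenation of C11 (adds C13), C8 desilylation, acylation with silyl-protected 2-(hydroxymethyl)acrylic acid, one fluoride deprotection.
- The acyclic precursor comes from a C6 aldehyde by Felkin-controlled Nozaki–Hiyama–Kishi addition of a 3-iodoacrylate (forms C6–C7, sets C6), then C8 unmasking and oxidation.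
- The C5–C10 bond with its tertiary/quaternary stereodiad is made by an enantioselective boron-enolate Ireland–Claisen rearrangement of an itaconate-derived ester of an (E)-trisubstituted allylic alcohol (from alkyne carboalumination).
- Ring order: the molecule has one ring (the cyclohexane), and it is formed in the key step.

Key step: step 13

Remark (numbering and abbreviations): ring C5–C10; C10 quaternary (methyl, vinyl C1=C2); C5 bears C4(=C3H2)–C15H2O; C6–O; C7 bears C11(=C13H2)–C12O2; C8–O; C9H2. TBS = tert-butyldimethylsilyl, TBDPS = tert-butyldiphenylsilyl, TES = triethylsilyl, TMSE = 2-(trimethylsilyl)ethyl.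

Assumption: the (R,R)-configured boron controller of step 5 is taken to give the (2R,3S) acid; the sense of induction is to be confirmed on the rearranged acid, and the (S,S)-controller is used with no other change if the opposite sense is found.

**Route**

Step 1
Reactants: 1 4-(tert-butyldimethylsilyloxy)but-1-yne
Product: 4 (E)-5-(TBSO)-3-methylpent-2-en-1-ol, via alkenyldimethylalane 2 (not isolated), via lithium alkenylaluminate 3 (not isolated)
Conditions: Me3Al (2.5 equiv), Cp2ZrCl2 (0.25 equiv), CH2Cl2, 0 °C → rt; evaporate; n-BuLi, THF–hexane, −78 → 0 °C; (CH2O)n, rt; aq. Rochelle salt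
Reagents that add atoms: trimethylaluminium C[Al](C)C; paraformaldehyde (as formaldehyde) C=O
Why: Zirconium-catalysed methylalumination of a terminal alkyne (Negishi carboalumination) is a syn addition with aluminium at the terminus, so hydroxymethylation of the derived aluminate with retention should fix the (E)-trisubstituted alkene that later dictates the C10 configuration.

Step 2
Reactants: 4 (E)-5-(TBSO)-3-methylpent-2-en-1-ol; 5 itaconic anhydride
Product: 6 2-methylidene-4-oxo-4-{[(E)-5-(TBSO)-3-methylpent-2-enyl]oxy}butanoic acid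
Conditions: toluene, 60 °C, no base
Reagents that add atoms: none
Why: Alcoholysis of itaconic anhydride (anhydride ring opening) should occur at the saturated, non-conjugated carbonyl and give the 4-monoester with the acrylic acid free, while the absence of base avoids isomerisation to the citraconate.

Step 3
Reactants: 6 2-methylidene-4-oxo-4-{[(E)-5-(TBSO)-3-methylpent-2-enyl]oxy}butanoic acid
Product: 8 (E)-5-(TBSO)-3-methylpent-2-enyl 3-(hydroxymethyl)but-3-enoate, via mixed carbonic anhydride 7 (not isolated)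
Conditions: i-BuOCOCl, N-methylmorpholine, THF, −15 °C; then NaBH4, THF–H2O, −15 → 0 °C; pH 7 quench
Reagents that add atoms: none
Why: Activation of the free acid as a mixed carbonic anhydride lets borohydride perform a 1,2-reduction to the allylic alcohol at low temperature, while the much less electrophilic allyl ester should stay intact.

Step 4
Reactants: 8 (E)-5-(TBSO)-3-methylpent-2-enyl 3-(hydroxymethyl)but-3-enoate
Product: 9 (E)-5-(TBSO)-3-methylpent-2-enyl 3-[(TBDPSO)methyl]but-3-enoate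
Conditions: TBDPSCl, imidazole, CH2Cl2, 0 °C → rt
Reagents that add atoms: tert-butyldiphenylsilyl chloride CC(C)(C)[Si](Cl)(c1ccccc1)c1ccccc1
Why: Standard silylation of a primary allylic alcohol, carried out at once to forestall lactonisation; TBDPS is chosen so that the primary TBS ether on the future C8 can later be removed in its presence.

Step 5
Reactants: 9 (E)-5-(TBSO)-3-methylpent-2-enyl 3-[(TBDPSO)methyl]but-3-enoate
Product: 12 (2R,3S)-5-(TBSO)-3-ethenyl-3-methyl-2-[3-(TBDPSO)prop-1-en-2-yl]pentanoic acid, via boron ketene acetal 10 (not isolated), via boryl ester 11 (not isolated)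
Conditions: pre-formed (4R,5R)-2-bromo-1,3-bis[3,5-bis(trifluoromethyl)phenylsulfonyl]-4,5-diphenyl-1,3,2-diazaborolidine (1.3 equiv), Et3N, toluene–hexane, −78 °C; then −20 → 4 °C; aq. work-up
Reagents that add atoms: none
Why: Enantioselective Ireland–Claisen rearrangement through a chiral boron enolate: soft enolisation in a non-polar medium should give the E(O)-ketene acetal, whose chair [3,3] shift with the (E)-allyl unit (C10 methyl and C5 alkenyl both axial) forms C5–C10 with the required relative configuration, while the C2-symmetric bis-sulfonamide ligand on boron selects the enolate face and so the absolute configuration.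

Step 6
Reactants: 12 (2R,3S)-5-(TBSO)-3-ethenyl-3-methyl-2-[3-(TBDPSO)prop-1-en-2-yl]pentanoic acid
Product: 13 (2R,3S)-5-(TBSO)-3-ethenyl-3-methyl-2-[3-(TBDPSO)prop-1-en-2-yl]pentan-1-ol
Conditions: LiAlH4, THF, 0 °C → rt; Fieser work-up
Reagents that add atoms: none
Why: Hydride reduction of the carboxylic acid to the primary alcohol leaves silyl ethers and isolated alkenes untouched and does not affect C5 or C10.

Step 7
Reactants: 13 (2R,3S)-5-(TBSO)-3-ethenyl-3-methyl-2-[3-(TBDPSO)prop-1-en-2-yl]pentan-1-ol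
Product: 14 (2R,3S)-5-(TBSO)-3-ethenyl-3-methyl-2-[3-(TBDPSO)prop-1-en-2-yl]pentanal
Conditions: Dess–Martin periodinane, pyridine, CH2Cl2, 0 °C; used crude
Reagents that add atoms: none
Why: Dess–Martin oxidation under buffered, non-basic conditions should give the β,γ-unsaturated aldehyde without epimerising C5 or moving the C4 methylene into conjugation.

Step 8
Reactants: 15 (E)-3-iodoacrylic acid; 16 2-(trimethylsilyl)ethanol
Product: 17 2-(trimethylsilyl)ethyl (E)-3-iodoacrylate
Conditions: DCC, DMAP (5 mol %), CH2Cl2, 0 °C → rt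
Reagents that add atoms: none
Why: Steglich esterification joins acid and alcohol under mild conditions that keep the (E)-iodoalkene geometry.

Step 9
Reactants: 14 (2R,3S)-5-(TBSO)-3-ethenyl-3-methyl-2-[3-(TBDPSO)prop-1-en-2-yl]pentanal; 17 2-(trimethylsilyl)ethyl (E)-3-iodoacrylate
Product: 18 2-(trimethylsilyl)ethyl (2E,4S,5R,6S)-8-(TBSO)-6-ethenyl-4-hydroxy-6-methyl-5-[3-(TBDPSO)prop-1-en-2-yl]oct-2-enoate
Conditions: CrCl2 (5 equiv), NiCl2 (2 mol %), DMSO, rt; aq. work-up
Reagents that add atoms: none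
Why: Nozaki–Hiyama–Kishi coupling: the alkenylchromium(III) species from the (E)-iodoacrylate adds to the hindered aldehyde without base and with retention of alkene geometry, and Felkin–Anh attack anti to the quaternary C10 substituent should set the C6 carbinol as the (4S) epimer.

Step 10
Reactants: 18 2-(trimethylsilyl)ethyl (2E,4S,5R,6S)-8-(TBSO)-6-ethenyl-4-hydroxy-6-methyl-5-[3-(TBDPSO)prop-1-en-2-yl]oct-2-enoate
Product: 19 2-(trimethylsilyl)ethyl (2E,4S,5R,6S)-4,8-bis(TBSO)-6-ethenyl-6-methyl-5-[3-(TBDPSO)prop-1-en-2-yl]oct-2-enoate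
Conditions: TBSOTf, 2,6-lutidine, CH2Cl2, −78 → 0 °C
Reagents that add atoms: tert-butyldimethylsilyl triflate CC(C)(C)[Si](C)(C)OS(=O)(=O)C(F)(F)F
Why: Triflate-mediated silylation protects the hindered secondary alcohol without base-induced oxa-Michael or elimination chemistry of the γ-hydroxy enoate.

Step 11
Reactants: 19 2-(trimethylsilyl)ethyl (2E,4S,5R,6S)-4,8-bis(TBSO)-6-ethenyl-6-methyl-5-[3-(TBDPSO)prop-1-en-2-yl]oct-2-enoate
Product: 20 2-(trimethylsilyl)ethyl (2E,4S,5R,6S)-4-(TBSO)-6-ethenyl-8-hydroxy-6-methyl-5-[3-(TBDPSO)prop-1-en-2-yl]oct-2-enoate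
Conditions: HF·pyridine, pyridine, THF, 0 °C
Reagents that add atoms: none
Why: Buffered HF·pyridine desilylation discriminates on steric grounds and should remove only the primary TBS ether at C8, leaving the hindered secondary TBS ether, the TBDPS ether and the TMSE ester.

Step 12
Reactants: 20 2-(trimethylsilyl)ethyl (2E,4S,5R,6S)-4-(TBSO)-6-ethenyl-8-hydroxy-6-methyl-5-[3-(TBDPSO)prop-1-en-2-yl]oct-2-enoate
Product: 21 2-(trimethylsilyl)ethyl (2E,4S,5R,6S)-4-(TBSO)-6-ethenyl-6-methyl-8-oxo-5-[3-(TBDPSO)prop-1-en-2-yl]oct-2-enoate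
Conditions: Dess–Martin periodinane, pyridine, CH2Cl2, 0 °C → rt
Reagents that add atoms: none
Why: Dess–Martin oxidation of the primary alcohol gives the C8 aldehyde, whose α-CH2 sits next to the quaternary carbon, with all other functionality untouched.

Step 13
Reactants: 21 2-(trimethylsilyl)ethyl (2E,4S,5R,6S)-4-(TBSO)-6-ethenyl-6-methyl-8-oxo-5-[3-(TBDPSO)prop-1-en-2-yl]oct-2-enoate
Product: 22 2-(trimethylsilyl)ethyl [(5R,6R,7R,8S,10S)-6-(TBSO)-8-hydroxy-10-methyl-5-[3-(TBDPSO)prop-1-en-2-yl]-10-vinylcyclohexan-7-yl]acetate (skeleton numbering; C7/C8 trans)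
Conditions: divided cell, Pb cathode, Pt anode, 0.1 M Et4NOTs in MeCN, dimethyl malonate (2 equiv), −2.3 V vs SCE, 0 °C → rt, about 2 F/mol, substrate 5 mM
Reagents that add atoms: none
Why: At the controlled potential the (E)-enoate, the most easily reduced group, takes up one electron and the radical anion bonds through its β-carbon C7 to the C8 carbonyl carbon (equivalently a ketyl–enoate coupling), after which a second electron and two protons from dimethyl malonate give the γ-hydroxy ester; the closest known reaction type is the electroreductive cyclisation of ω-oxo-α,β-unsaturated esters, whose chemical counterpart is the SmI2 ketyl–olefin cyclisation. The cyclohexane (C5–C10) closes in the 6-exo-trig mode, helped by the quaternary C10 (Thorpe–Ingold effect). C8 is controlled by the axial C10 methyl of the chair-like transition state, a chair fixed by the equatorial C5 alkenyl, C6 silyloxy and C10 vinyl groups, which pushes the aldehyde oxygen equatorial to avoid a 1,3-diaxial contact. C7 is controlled by the (E)-enoate geometry and the adjacent C6 silyloxy group: the ester arm sits equatorial, the new bond forms anti to the C6–O bond and the developing alkoxide and ester enolate point away from each other, so the C7/C8-trans, all-equatorial product is expected. The step needs cyclisation to win over enoate saturation, hydrodimerisation, loss of the γ-silyloxy group and lactonisation, which high dilution, potential control at the enoate wave, the buffering proton donor, the poor silyloxide leaving group and the bulky TMSE ester are meant to secure.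

Step 14
Reactants: 22 2-(trimethylsilyl)ethyl [(5R,6R,7R,8S,10S)-6-(TBSO)-8-hydroxy-10-methyl-5-[3-(TBDPSO)prop-1-en-2-yl]-10-vinylcyclohexan-7-yl]acetate
Product: 23 2-(trimethylsilyl)ethyl [(5R,6R,7R,8S,10S)-6-(TBSO)-8-(TESO)-10-methyl-5-[3-(TBDPSO)prop-1-en-2-yl]-10-vinylcyclohexan-7-yl]acetate
Conditions: TESOTf, 2,6-lutidine, CH2Cl2, −78 °C
Reagents that add atoms: triethylsilyl triflate CC[Si](CC)(CC)OS(=O)(=O)C(F)(F)F
Why: Silylation of the equatorial C8 alcohol stops lactonisation onto C12 and masks the hydroxyl for the enolate step, and TES is chosen because it can later be removed beside TBS and TBDPS ethers.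

Step 15
Reactants: 23 2-(trimethylsilyl)ethyl [(5R,6R,7R,8S,10S)-6-(TBSO)-8-(TESO)-10-methyl-5-[3-(TBDPSO)prop-1-en-2-yl]-10-vinylcyclohexan-7-yl]acetate
Product: 26 2-(trimethylsilyl)ethyl 2-[(5R,6R,7R,8S,10S)-6-(TBSO)-8-(TESO)-10-methyl-5-[3-(TBDPSO)prop-1-en-2-yl]-10-vinylcyclohexan-7-yl]acrylate, via Mannich base 24 (not isolated), via trimethylammonium iodide 25 (not isolated)
Conditions: LDA, THF, −78 °C; Eschenmoser's salt, −78 °C → rt; crude, MeI, MeOH, rt; DBU, CH2Cl2, rt
Reagents that add atoms: Eschenmoser's salt (dimethylmethylideneammonium iodide) C=[N+](C)C.[I-]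
Why: α-Methylenation by Mannich reaction of the ester lithium enolate with Eschenmoser's salt, N-methylation and base-induced elimination of trimethylamine; no leaving group sits β to the enolate carbon, so C7 and the silyl ethers should be unaffected.

Step 16
Reactants: 26 2-(trimethylsilyl)ethyl 2-[(5R,6R,7R,8S,10S)-6-(TBSO)-8-(TESO)-10-methyl-5-[3-(TBDPSO)prop-1-en-2-yl]-10-vinylcyclohexan-7-yl]acrylate
Product: 27 2-(trimethylsilyl)ethyl 2-[(5R,6R,7R,8S,10S)-6-(TBSO)-8-hydroxy-10-methyl-5-[3-(TBDPSO)prop-1-en-2-yl]-10-vinylcyclohexan-7-yl]acrylate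
Conditions: HF·pyridine, pyridine, THF, 0 °C; used at once
Reagents that add atoms: none
Why: Selective desilylation: the TES ether is far more labile to buffered HF than the hindered secondary TBS and the TBDPS ethers, and the mildly acidic medium should not open a path to the 8,12-lactone.

Step 17
Reactants: 28 ethyl 2-(hydroxymethyl)acrylate
Product: 29 ethyl 2-[(TBSO)methyl]acrylate
Conditions: TBSCl, imidazole, CH2Cl2, 0 °C → rt
Reagents that add atoms: tert-butyldimethylsilyl chloride CC(C)(C)[Si](C)(C)Cl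
Why: Standard silylation of the primary allylic alcohol so that the acid can be activated without self-acylation.

Step 18
Reactants: 29 ethyl 2-[(TBSO)methyl]acrylate
Product: 30 2-[(TBSO)methyl]acrylic acid
Conditions: LiOH, THF–H2O, 0 °C → rt; dilute HCl to pH 4, 0 °C
Reagents that add atoms: lithium hydroxide [Li+].[OH-]
Why: Saponification of the ethyl ester with hydroxide at low temperature proceeds faster than conjugate addition to the α-substituted acrylate and leaves the silyl ether in place.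

Step 19
Reactants: 27 2-(trimethylsilyl)ethyl 2-[(5R,6R,7R,8S,10S)-6-(TBSO)-8-hydroxy-10-methyl-5-[3-(TBDPSO)prop-1-en-2-yl]-10-vinylcyclohexan-7-yl]acrylate; 30 2-[(TBSO)methyl]acrylic acid
Product: 32 2-(trimethylsilyl)ethyl 2-[(5R,6R,7R,8S,10S)-6-(TBSO)-8-{2-[(TBSO)methyl]acryloyloxy}-10-methyl-5-[3-(TBDPSO)prop-1-en-2-yl]-10-vinylcyclohexan-7-yl]acrylate, via Yamaguchi mixed anhydride 31 (not isolated)
Conditions: 30 (2 equiv), 2,4,6-trichlorobenzoyl chloride, Et3N, THF, rt; then 27, DMAP, toluene, 0 °C → rt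
Reagents that add atoms: none
Why: Yamaguchi esterification: the mixed trichlorobenzoic anhydride with DMAP should acylate the hindered equatorial C8 alcohol faster than it can close onto the C12 ester, with retention at C8.

Step 20
Reactants: 32 2-(trimethylsilyl)ethyl 2-[(5R,6R,7R,8S,10S)-6-(TBSO)-8-{2-[(TBSO)methyl]acryloyloxy}-10-methyl-5-[3-(TBDPSO)prop-1-en-2-yl]-10-vinylcyclohexan-7-yl]acrylate
Product: 33 CNP0509685.1, 2-[(5R,6R,7S,8S,10S)-6-hydroxy-8-[2-(hydroxymethyl)acryloyloxy]-5-(3-hydroxyprop-1-en-2-yl)-10-methyl-10-vinylcyclohexan-7-yl]acrylic acid (skeleton numbering)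
Conditions: TBAF (8 equiv), AcOH (4 equiv), THF, 0 °C → rt; pH 5 phosphate buffer work-up
Reagents that add atoms: none
Why: Fluoride-mediated global deprotection cleaves the Si–O bonds and fragments the TMSE ester with loss of ethylene in one operation; the TMSE ester and the primary silyl ethers should fall before the hindered C6 silyl ether, so C12 is already a carboxylate when the C6 hydroxyl appears and cannot lactonise, and acetic acid buffering protects the two acrylates.

**Compound list**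

1 | 4-(tert-butyldimethylsilyloxy)but-1-yne | C#CCCO[Si](C)(C)C(C)(C)C | starting material
2 | (E)-[4-(TBSO)-2-methylbut-1-enyl]dimethylalane | C[Al](C)/C=C(C)/CCO[Si](C)(C)C(C)(C)C | intermediate (not isolated)
3 | lithium butyl[(E)-4-(TBSO)-2-methylbut-1-enyl]dimethylaluminate | [Li+].CCCC[Al-](C)(C)/C=C(C)/CCO[Si](C)(C)C(C)(C)C | intermediate (not isolated)
4 | (E)-5-(TBSO)-3-methylpent-2-en-1-ol | OC/C=C(C)/CCO[Si](C)(C)C(C)(C)C | intermediate
5 | itaconic anhydride | C=C1CC(=O)OC1=O | starting material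
6 | 2-methylidene-4-oxo-4-{[(E)-5-(TBSO)-3-methylpent-2-enyl]oxy}butanoic acid | C=C(CC(=O)OC/C=C(C)/CCO[Si](C)(C)C(C)(C)C)C(=O)O | intermediate
7 | isobutyl carbonic mixed anhydride of 6 | C=C(CC(=O)OC/C=C(C)/CCO[Si](C)(C)C(C)(C)C)C(=O)OC(=O)OCC(C)C | intermediate (not isolated)
8 | (E)-5-(TBSO)-3-methylpent-2-enyl 3-(hydroxymethyl)but-3-enoate | C=C(CO)CC(=O)OC/C=C(C)/CCO[Si](C)(C)C(C)(C)C | intermediate
9 | (E)-5-(TBSO)-3-methylpent-2-enyl 3-[(TBDPSO)methyl]but-3-enoate | C=C(CO[Si](c1ccccc1)(c1ccccc1)C(C)(C)C)CC(=O)OC/C=C(C)/CCO[Si](C)(C)C(C)(C)C | intermediate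
10 | E(O)-boron ketene acetal of 9 (O-[(4R,5R)-diazaborolidin-2-yl]; alkenyl group cis to the allyloxy oxygen) | C=C(CO[Si](c1ccccc1)(c1ccccc1)C(C)(C)C)/C=C(/OB1N(S(=O)(=O)c2cc(C(F)(F)F)cc(C(F)(F)F)c2)[C@H](c2ccccc2)[C@@H](c2ccccc2)N1S(=O)(=O)c1cc(C(F)(F)F)cc(C(F)(F)F)c1)OC/C=C(C)/CCO[Si](C)(C)C(C)(C)C | intermediate (not isolated)
11 | (4R,5R)-diazaborolidin-2-yl ester of acid 12 | CC(C)(C)[Si](C)(C)OCC[C@@](C)(C=C)[C@H](C(=C)CO[Si](c1ccccc1)(c1ccccc1)C(C)(C)C)C(=O)OB1N(S(=O)(=O)c2cc(C(F)(F)F)cc(C(F)(F)F)c2)[C@H](c2ccccc2)[C@@H](c2ccccc2)N1S(=O)(=O)c1cc(C(F)(F)F)cc(C(F)(F)F)c1 | intermediate (not isolated)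
12 | (2R,3S)-5-(TBSO)-3-ethenyl-3-methyl-2-[3-(TBDPSO)prop-1-en-2-yl]pentanoic acid | CC(C)(C)[Si](C)(C)OCC[C@@](C)(C=C)[C@H](C(=C)CO[Si](c1ccccc1)(c1ccccc1)C(C)(C)C)C(=O)O | intermediate
13 | (2R,3S)-5-(TBSO)-3-ethenyl-3-methyl-2-[3-(TBDPSO)prop-1-en-2-yl]pentan-1-ol | CC(C)(C)[Si](C)(C)OCC[C@@](C)(C=C)[C@H](C(=C)CO[Si](c1ccccc1)(c1ccccc1)C(C)(C)C)CO | intermediate
14 | (2R,3S)-5-(TBSO)-3-ethenyl-3-methyl-2-[3-(TBDPSO)prop-1-en-2-yl]pentanal | CC(C)(C)[Si](C)(C)OCC[C@@](C)(C=C)[C@H](C(=C)CO[Si](c1ccccc1)(c1ccccc1)C(C)(C)C)C=O | intermediate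
15 | (E)-3-iodoacrylic acid | OC(=O)/C=C/I | starting material
16 | 2-(trimethylsilyl)ethanol | OCC[Si](C)(C)C | starting material
17 | 2-(trimethylsilyl)ethyl (E)-3-iodoacrylate | I/C=C/C(=O)OCC[Si](C)(C)C | intermediate
18 | 2-(trimethylsilyl)ethyl (2E,4S,5R,6S)-8-(TBSO)-6-ethenyl-4-hydroxy-6-methyl-5-[3-(TBDPSO)prop-1-en-2-yl]oct-2-enoate | CC(C)(C)[Si](C)(C)OCC[C@@](C)(C=C)[C@H](C(=C)CO[Si](c1ccccc1)(c1ccccc1)C(C)(C)C)[C@@H](O)/C=C/C(=O)OCC[Si](C)(C)C | intermediate
19 | 2-(trimethylsilyl)ethyl (2E,4S,5R,6S)-4,8-bis(TBSO)-6-ethenyl-6-methyl-5-[3-(TBDPSO)prop-1-en-2-yl]oct-2-enoate | CC(C)(C)[Si](C)(C)OCC[C@@](C)(C=C)[C@H](C(=C)CO[Si](c1ccccc1)(c1ccccc1)C(C)(C)C)[C@@H](O[Si](C)(C)C(C)(C)C)/C=C/C(=O)OCC[Si](C)(C)C | intermediate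
20 | 2-(trimethylsilyl)ethyl (2E,4S,5R,6S)-4-(TBSO)-6-ethenyl-8-hydroxy-6-methyl-5-[3-(TBDPSO)prop-1-en-2-yl]oct-2-enoate | OCC[C@@](C)(C=C)[C@H](C(=C)CO[Si](c1ccccc1)(c1ccccc1)C(C)(C)C)[C@@H](O[Si](C)(C)C(C)(C)C)/C=C/C(=O)OCC[Si](C)(C)C | intermediate
21 | 2-(trimethylsilyl)ethyl (2E,4S,5R,6S)-4-(TBSO)-6-ethenyl-6-methyl-8-oxo-5-[3-(TBDPSO)prop-1-en-2-yl]oct-2-enoate (key-step precursor) | O=CC[C@@](C)(C=C)[C@H](C(=C)CO[Si](c1ccccc1)(c1ccccc1)C(C)(C)C)[C@@H](O[Si](C)(C)C(C)(C)C)/C=C/C(=O)OCC[Si](C)(C)C | intermediate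
22 | 2-(trimethylsilyl)ethyl [(5R,6R,7R,8S,10S)-6-(TBSO)-8-hydroxy-10-methyl-5-[3-(TBDPSO)prop-1-en-2-yl]-10-vinylcyclohexan-7-yl]acetate (key-step product) | C=C[C@]1(C)C[C@H](O)[C@@H](CC(=O)OCC[Si](C)(C)C)[C@H](O[Si](C)(C)C(C)(C)C)[C@H]1C(=C)CO[Si](c1ccccc1)(c1ccccc1)C(C)(C)C | intermediate
23 | C8 triethylsilyl ether of 22 | C=C[C@]1(C)C[C@H](O[Si](CC)(CC)CC)[C@@H](CC(=O)OCC[Si](C)(C)C)[C@H](O[Si](C)(C)C(C)(C)C)[C@H]1C(=C)CO[Si](c1ccccc1)(c1ccccc1)C(C)(C)C | intermediate
24 | Mannich base: C11-(dimethylaminomethyl) derivative of 23 (C11 epimers) | C=C[C@]1(C)C[C@H](O[Si](CC)(CC)CC)[C@@H](C(CN(C)C)C(=O)OCC[Si](C)(C)C)[C@H](O[Si](C)(C)C(C)(C)C)[C@H]1C(=C)CO[Si](c1ccccc1)(c1ccccc1)C(C)(C)C | intermediate (not isolated)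
25 | trimethylammonium iodide from 24 | C=C[C@]1(C)C[C@H](O[Si](CC)(CC)CC)[C@@H](C(C[N+](C)(C)C)C(=O)OCC[Si](C)(C)C)[C@H](O[Si](C)(C)C(C)(C)C)[C@H]1C(=C)CO[Si](c1ccccc1)(c1ccccc1)C(C)(C)C.[I-] | intermediate (not isolated)
26 | 2-(trimethylsilyl)ethyl 2-[(5R,6R,7R,8S,10S)-6-(TBSO)-8-(TESO)-10-methyl-5-[3-(TBDPSO)prop-1-en-2-yl]-10-vinylcyclohexan-7-yl]acrylate | C=C[C@]1(C)C[C@H](O[Si](CC)(CC)CC)[C@@H](C(=C)C(=O)OCC[Si](C)(C)C)[C@H](O[Si](C)(C)C(C)(C)C)[C@H]1C(=C)CO[Si](c1ccccc1)(c1ccccc1)C(C)(C)C | intermediate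
27 | 2-(trimethylsilyl)ethyl 2-[(5R,6R,7R,8S,10S)-6-(TBSO)-8-hydroxy-10-methyl-5-[3-(TBDPSO)prop-1-en-2-yl]-10-vinylcyclohexan-7-yl]acrylate | C=C[C@]1(C)C[C@H](O)[C@@H](C(=C)C(=O)OCC[Si](C)(C)C)[C@H](O[Si](C)(C)C(C)(C)C)[C@H]1C(=C)CO[Si](c1ccccc1)(c1ccccc1)C(C)(C)C | intermediate
28 | ethyl 2-(hydroxymethyl)acrylate | C=C(CO)C(=O)OCC | starting material
29 | ethyl 2-[(TBSO)methyl]acrylate | C=C(CO[Si](C)(C)C(C)(C)C)C(=O)OCC | intermediate
30 | 2-[(TBSO)methyl]acrylic acid | C=C(CO[Si](C)(C)C(C)(C)C)C(=O)O | intermediate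
31 | 2-[(TBSO)methyl]acrylic 2,4,6-trichlorobenzoic anhydride | C=C(CO[Si](C)(C)C(C)(C)C)C(=O)OC(=O)c1c(Cl)cc(Cl)cc1Cl | intermediate (not isolated)
32 | fully protected ester (C6–OTBS, C15–OTBDPS, side-chain OTBS, C12 TMSE ester) | C=C[C@]1(C)C[C@H](OC(=O)C(=C)CO[Si](C)(C)C(C)(C)C)[C@@H](C(=C)C(=O)OCC[Si](C)(C)C)[C@H](O[Si](C)(C)C(C)(C)C)[C@H]1C(=C)CO[Si](c1ccccc1)(c1ccccc1)C(C)(C)C | intermediate
33 | CNP0509685.1, (5R,6R,7S,8S,10S) | C=C[C@]1(C)C[C@H](OC(=O)C(=C)CO)[C@@H](C(=C)C(=O)O)[C@H](O)[C@H]1C(=C)CO | target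

**Step count and risks**

Total step count: 20. Longest linear sequence: 17 steps (steps 1–7, 9–16, 19, 20); steps 8, 17 and 18 are side branches.

Steps most likely to fail:

1. Step 13 (cathodic ring closure). What may go wrong: two-electron saturation of the enoate or reductive loss of the C6 silyloxy group outruns C7–C8 bond formation; the chair preference is too weak and facial selectivity at C7/C8 is poor; or the C8 alkoxide closes onto the ester. Fallback: the electrode is replaced by a stoichiometric, oxophilic one-electron reductant, which changes the order of events. From 21, SmI2 (2.5 equiv) in THF with MeOH or t-BuOH at −78 °C reduces the aldehyde first, and the samarium(III)-bound ketyl adds to the enoate in a metal-organised 6-exo ketyl–olefin cyclisation. The route is rejoined at 22, and no new compound is made (F0).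

2. Step 5 (enantioselective Ireland–Claisen). What may go wrong: proton shift of the boron dienolate into conjugation before the slow quaternary-centre-forming shift; formation of the wrong enolate geometry; or insufficient facial discrimination by the boron ligand. Fallback: from 9, a racemic silyl-ketene-acetal Ireland–Claisen followed by classical resolution. LDA in THF at −78 °C and then TMSCl/Et3N give the E(O)-trimethylsilyl ketene acetal F1, which rearranges on warming through the same chair to the racemic trimethylsilyl ester F2. Hydrolysis gives the racemic acid F3, and fractional crystallisation of the 1-phenylethylammonium salt F4 (amine enantiomer chosen so that the salt of the (2R,3S) acid is the less soluble one) followed by acidification rejoins the route at 12.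

3. Step 9 (C6 carbinol by NHK addition). What may go wrong: poor or inverted facial selectivity if the C4 alkenyl group, not the quaternary C10 group, takes the anti position in the Felkin–Anh transition state. Fallback: from 18 as obtained (C6 epimer mixture), Dess–Martin oxidation gives the 4-oxo-2-enoate F5. Luche 1,2-reduction (NaBH4, CeCl3, MeOH, −78 °C) then makes hydride the entering group, so the same facial bias delivers the opposite C6 configuration to that of the carbon addition. If the substrate bias is weak, an oxazaborolidine-catalysed (CBS) reduction with catecholborane, with the catalyst antipode chosen on the first result, sets C6 under reagent control. Either way the route is rejoined at 18.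

Further compounds
F0 | step 13 | none | none
F1 | step 5 | E(O)-trimethylsilyl ketene acetal of 9 | C=C(CO[Si](c1ccccc1)(c1ccccc1)C(C)(C)C)/C=C(/O[Si](C)(C)C)OC/C=C(C)/CCO[Si](C)(C)C(C)(C)C
F2 | step 5 | racemic trimethylsilyl ester of the (2R*,3S*) acid (one enantiomer drawn) | CC(C)(C)[Si](C)(C)OCC[C@@](C)(C=C)[C@H](C(=C)CO[Si](c1ccccc1)(c1ccccc1)C(C)(C)C)C(=O)O[Si](C)(C)C
F3 | step 5 | racemic (2R*,3S*)-5-(TBSO)-3-ethenyl-3-methyl-2-[3-(TBDPSO)prop-1-en-2-yl]pentanoic acid (one enantiomer drawn) | CC(C)(C)[Si](C)(C)OCC[C@@](C)(C=C)[C@H](C(=C)CO[Si](c1ccccc1)(c1ccccc1)C(C)(C)C)C(=O)O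
F4 | step 5 | 1-phenylethylammonium salt of the (2R,3S) acid (amine stereocentre left unspecified in the SMILES) | CC(C)(C)[Si](C)(C)OCC[C@@](C)(C=C)[C@H](C(=C)CO[Si](c1ccccc1)(c1ccccc1)C(C)(C)C)C(=O)[O-].CC([NH3+])c1ccccc1
F5 | step 9 | 2-(trimethylsilyl)ethyl (2E,5R,6S)-8-(TBSO)-6-ethenyl-6-methyl-4-oxo-5-[3-(TBDPSO)prop-1-en-2-yl]oct-2-enoate | CC(C)(C)[Si](C)(C)OCC[C@@](C)(C=C)[C@H](C(=C)CO[Si](c1ccccc1)(c1ccccc1)C(C)(C)C)C(=O)/C=C/C(=O)OCC[Si](C)(C)C
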